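The synthesis rests on disconnecting the furan C2=C3 bond of the central benzofuran: C3 carries the CH2 arm to ring C, C2 carries ring B, and O1–C2 is already in place as an aryl ester. Both carbons are then carbonyl carbons, C3 the ketone of a ring-A deoxybenzoin and C2 the carboxyl carbon of a ring-B benzoate on the ortho phenol oxygen. Low-valent titanium couples the two reductively, removes both oxygens and so closes and aromatises the furan in a single operation. The precursor is a penta-MOM o-aroyloxy deoxybenzoin whose ring-C bromide later takes up the 3-bromocoumarin by Suzuki coupling.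

Key step: step 12

Remark on stereochemistry: the target has no stereocentre and no stereogenic double bond; it is achiral, so no step has to set or preserve configuration.

Remark on design: every phenol that must last to the end is a MOM ether. The ortho phenol of ring A travels as a PMB ether so that it alone can be freed. The ester is made with a carbodiimide, so that no acid chloride and no HCl meet the MOM groups. One Claisen-derived aldehyde (14) supplies both the ring-B acid and the coumarin.

Step 1
Reactants: 1 2,4-dihydroxyacetophenone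
Product: 2 1-[2-hydroxy-4-(methoxymethoxy)phenyl]ethanone
Conditions: MOMCl (1.1 equiv), K2CO3, acetone, rt
Reagents that add atoms: chloromethyl methyl ether, COCCl
Why: Williamson-type O-alkylation in which the 2-OH, hydrogen-bonded to the ketone, is far less nucleophilic, so only the 4-OH should be protected.

Step 2
Reactants: 2 1-[2-hydroxy-4-(methoxymethoxy)phenyl]ethanone
Product: 3 1-[2-(4-methoxybenzyloxy)-4-(methoxymethoxy)phenyl]ethanone
Conditions: PMBCl (1.3 equiv), K2CO3, KI (cat.), DMF, 60 °C
Reagents that add atoms: 4-methoxybenzyl chloride, COc1ccc(CCl)cc1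
Why: Williamson etherification of the chelated phenol under more forcing conditions gives a base-stable ether that can later be removed oxidatively without touching MOM.

Step 3
Reactants: 4 4,6-dibromoresorcinol
Product: 5 1,5-dibromo-2,4-bis(methoxymethoxy)benzene
Conditions: NaH (2.4 equiv), MOMCl (2.4 equiv), DMF, 0 °C→rt
Reagents that add atoms: chloromethyl methyl ether, COCCl
Why: double Williamson-type O-alkylation of an acidic bromophenol; the product is symmetrical, so either bromide is equivalent in the next step.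

Step 4
Reactants: 3 1-[2-(4-methoxybenzyloxy)-4-(methoxymethoxy)phenyl]ethanone; 5 1,5-dibromo-2,4-bis(methoxymethoxy)benzene (3 equiv)
Product: 6 2-[5-bromo-2,4-bis(methoxymethoxy)phenyl]-1-[2-(4-methoxybenzyloxy)-4-(methoxymethoxy)phenyl]ethanone
Conditions: Pd2(dba)3 (2 mol%), Xantphos (5 mol%), NaOtBu (2.2 equiv), THF, 70 °C
Reagents that add atoms: none
Why: palladium-catalysed α-arylation of a methyl aryl ketone enolate (Buchwald–Hartwig type); the threefold excess of the symmetrical, recoverable dibromide should hold the reaction at mono-coupling, and the product rests as its enolate, which resists a second arylation.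

Step 5
Reactants: 6 2-[5-bromo-2,4-bis(methoxymethoxy)phenyl]-1-[2-(4-methoxybenzyloxy)-4-(methoxymethoxy)phenyl]ethanone
Product: 7 2-[5-bromo-2,4-bis(methoxymethoxy)phenyl]-1-[2-hydroxy-4-(methoxymethoxy)phenyl]ethanone
Conditions: DDQ (1.3 equiv), CH2Cl2–pH 7 buffer (10:1), 0 °C→rt
Reagents that add atoms: none
Why: oxidative PMB cleavage (hydride abstraction from the electron-rich benzyl ether, then hydrolysis) should spare MOM ethers, the aryl bromide and the ketone, whose α-CH2 cannot support a cation.

Step 6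
Reactants: 8 2,4-dihydroxybenzaldehyde; 9 prenyl bromide (1.05 equiv)
Product: 10 2-hydroxy-4-(3-methylbut-2-enyloxy)benzaldehyde
Conditions: K2CO3, acetone, reflux
Reagents that add atoms: none
Why: Williamson etherification that is selective for the 4-OH because the 2-OH is tied up in a hydrogen bond to the aldehyde.

Step 7
Reactants: 10 2-hydroxy-4-(3-methylbut-2-enyloxy)benzaldehyde
Product: 11 2-(methoxymethoxy)-4-(3-methylbut-2-enyloxy)benzaldehyde
Conditions: NaH (1.2 equiv), MOMCl (1.2 equiv), DMF, 0 °C→rt
Reagents that add atoms: chloromethyl methyl ether, COCCl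
Why: O-alkylation of the chelated phenoxide removes the hydrogen bond that would otherwise steer the coming rearrangement to C3.

Step 8
Reactants: 11 2-(methoxymethoxy)-4-(3-methylbut-2-enyloxy)benzaldehyde
Product: 13 4-hydroxy-2-(methoxymethoxy)-5-(2-methylbut-3-en-2-yl)benzaldehyde, via ortho-dienone 12 (not isolated)
Conditions: PhNEt2, 195 °C, sealed tube, Ar; stopped at full conversion
Reagents that add atoms: none
Why: aromatic Claisen rearrangement, a [3,3] shift with allyl inversion that turns the prenyl ether into a 1,1-dimethylallyl group on an ortho carbon; C5 should be preferred over C3, which is wedged between two oxygens and lies next to a meta donor that directs away from itself, and dienone 12 then tautomerises to the phenol.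

Step 9
Reactants: 13 4-hydroxy-2-(methoxymethoxy)-5-(2-methylbut-3-en-2-yl)benzaldehyde
Product: 14 2,4-bis(methoxymethoxy)-5-(2-methylbut-3-en-2-yl)benzaldehyde
Conditions: MOMCl (1.5 equiv), K2CO3, acetone, rt→40 °C
Reagents that add atoms: chloromethyl methyl ether, COCCl
Why: Williamson-type alkylation of an acidic phenol para to the formyl group; capping it also ends any risk that it adds to the neighbouring alkene.

Step 10
Reactants: 14 2,4-bis(methoxymethoxy)-5-(2-methylbut-3-en-2-yl)benzaldehyde
Product: 15 2,4-bis(methoxymethoxy)-5-(2-methylbut-3-en-2-yl)benzoic acid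
Conditions: NaClO2, NaH2PO4, 2-methyl-2-butene (20 equiv), t-BuOH–THF–H2O, 0 °C→rt; work-up at pH 4
Reagents that add atoms: sodium chlorite, [Na+].[O-]Cl=O
Why: Pinnick oxidation at about pH 4, mild enough for MOM ethers, with the alkene scavenger intercepting HOCl before it reaches the vinyl group or the electron-rich ring.

Step 11
Reactants: 7 2-[5-bromo-2,4-bis(methoxymethoxy)phenyl]-1-[2-hydroxy-4-(methoxymethoxy)phenyl]ethanone; 15 2,4-bis(methoxymethoxy)-5-(2-methylbut-3-en-2-yl)benzoic acid
Product: 16 2-{2-[5-bromo-2,4-bis(methoxymethoxy)phenyl]acetyl}-5-(methoxymethoxy)phenyl 2,4-bis(methoxymethoxy)-5-(2-methylbut-3-en-2-yl)benzoate (the o-aroyloxy deoxybenzoin)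
Conditions: EDC·HCl (1.5 equiv), DMAP (1.0 equiv), CH2Cl2, 0 °C→rt
Reagents that add atoms: none
Why: Steglich esterification through the acylpyridinium acylates the phenol under near-neutral conditions, with no enolate that could start a Baker–Venkataraman acyl shift.

Step 12
Reactants: 16 the o-aroyloxy deoxybenzoin
Product: 18 3-[5-bromo-2,4-bis(methoxymethoxy)benzyl]-2-[2,4-bis(methoxymethoxy)-5-(2-methylbut-3-en-2-yl)phenyl]-6-(methoxymethoxy)benzofuran, via titanium 2,3-diolate 17 (not isolated)
Conditions: TiCl3(DME)1.5 (8 equiv), Zn–Cu couple (20 equiv), DME, reflux 2 h; then 16 by syringe pump over 8 h at reflux (final ca. 0.01 M); aq. K2CO3 work-up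
Reagents that add atoms: none
Why: Low-valent titanium reduces the aryl ketone of 16 to a titanium-bound ketyl (or dianion) at the future C3, which adds to the carbonyl carbon of the ortho benzoate, the future C2, in a 5-exo-trig closure that completes the ring O1–C2–C3–C3a–C7a as the titanium diolate 17. The oxophilic metal then removes both oxygens, as in the second stage of a McMurry coupling, and leaves the aromatic furan C2=C3. The closest known reaction type is the titanium-induced intramolecular ketone–ester cyclisation of o-acyloxyaryl ketones to 2,3-disubstituted benzofurans. No stereocentre is formed, since C2 and C3 both end sp2. The step needs intramolecular ketone–ester coupling to win over ketyl dimerisation between molecules, over enolisation of the benzylic CH2 with acyl transfer to carbon, and over attack on C–Br or the MOM acetals. The ortho placement of the ester (five-membered transition state), slow addition at high dilution, the usual tolerance of aryl bromides, ethers and isolated alkenes, and the HCl-free TiCl3(DME)1.5/Zn–Cu reagent should secure this.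

Step 13
Reactants: 18 the penta-MOM benzofuran bromide
Product: 19 2-[2,4-bis(methoxymethoxy)-5-(2-methylbut-3-en-2-yl)phenyl]-3-[2,4-bis(methoxymethoxy)-5-(4,4,5,5-tetramethyl-1,3,2-dioxaborolan-2-yl)benzyl]-6-(methoxymethoxy)benzofuran
Conditions: B2pin2 (1.5 equiv), Pd(dppf)Cl2 (5 mol%), KOAc (3 equiv), dioxane, 90 °C
Reagents that add atoms: bis(pinacolato)diboron, CC1(C)OB(OC1(C)C)B1OC(C)(C)C(C)(C)O1
Why: Miyaura borylation of an electron-rich aryl bromide, in which the weak acetate base prevents the new boronate from coupling with unreacted bromide.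

Step 14
Reactants: 14 2,4-bis(methoxymethoxy)-5-(2-methylbut-3-en-2-yl)benzaldehyde
Product: 20 2-hydroxy-4-(methoxymethoxy)-5-(2-methylbut-3-en-2-yl)benzaldehyde
Conditions: MgBr2·OEt2 (2 equiv), Et2O–CH2Cl2, 0 °C→rt; aq. NH4Cl
Reagents that add atoms: none
Why: chelation-controlled Lewis-acid cleavage of an acetal ether ortho to a carbonyl group; magnesium bridges the aldehyde oxygen and the 2-O-aryl oxygen and so activates only that MOM group, while the 4-O-MOM cannot chelate.

Step 15
Reactants: 20 2-hydroxy-4-(methoxymethoxy)-5-(2-methylbut-3-en-2-yl)benzaldehyde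
Product: 22 3-bromo-7-(methoxymethoxy)-6-(2-methylbut-3-en-2-yl)-2H-chromen-2-one, via open-chain 2-bromoacrylate ester 21 (not isolated)
Conditions: Ph3P=C(Br)CO2Et (1.5 equiv), PhNEt2, 180 °C
Reagents that add atoms: ethyl bromo(triphenylphosphoranylidene)acetate, CCOC(=O)C(Br)=P(c1ccccc1)(c1ccccc1)c1ccccc1
Why: Wittig olefination with the stabilised α-bromo ylide followed by lactonisation (the phosphorane coumarin synthesis); the isomer with aryl cis to the ester (21) closes at once, and at 180 °C the other isomer should equilibrate through its o-quinone-methide tautomer and follow.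

Step 16
Reactants: 19 the benzofuran pinacol boronate; 22 3-bromo-7-(methoxymethoxy)-6-(2-methylbut-3-en-2-yl)-2H-chromen-2-one
Product: 23 hexa-MOM ether of the target: 3-{5-[(2-{2,4-bis(methoxymethoxy)-5-(2-methylbut-3-en-2-yl)phenyl}-6-(methoxymethoxy)benzofuran-3-yl)methyl]-2,4-bis(methoxymethoxy)phenyl}-7-(methoxymethoxy)-6-(2-methylbut-3-en-2-yl)-2H-chromen-2-one
Conditions: Pd(dppf)Cl2 (5 mol%), K2CO3 (3 equiv), dioxane–H2O (5:1), 80 °C
Reagents that add atoms: none
Why: Suzuki–Miyaura coupling of an aryl boronate with an activated α-bromo enoate, a fast oxidative-addition partner, under a mild carbonate base that should leave the lactone closed.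

Step 17
Reactants: 23 hexa-MOM ether of the target
Product: 24 the target, 3-{5-[(2-{2,4-dihydroxy-5-(2-methylbut-3-en-2-yl)phenyl}-6-hydroxybenzofuran-3-yl)methyl]-2,4-dihydroxyphenyl}-7-hydroxy-6-(2-methylbut-3-en-2-yl)-2H-chromen-2-one
Conditions: 3 M aq. HCl, MeOH–THF (1:1), 40 °C; stopped when the last MOM group is gone
Reagents that add atoms: none
Why: acid-catalysed acetal exchange removes all six MOM groups as dimethoxymethane, and dilute acid at mild temperature should be too weak to protonate the unactivated terminal alkenes or to open the coumarin.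

Compound list
1 | 2,4-dihydroxyacetophenone | CC(=O)c1ccc(O)cc1O | starting material
2 | 1-[2-hydroxy-4-(methoxymethoxy)phenyl]ethanone | CC(=O)c1ccc(OCOC)cc1O | intermediate
3 | 1-[2-(4-methoxybenzyloxy)-4-(methoxymethoxy)phenyl]ethanone | CC(=O)c1ccc(OCOC)cc1OCc1ccc(OC)cc1 | intermediate
4 | 4,6-dibromoresorcinol (4,6-dibromobenzene-1,3-diol) | Oc1cc(O)c(Br)cc1Br | starting material
5 | 1,5-dibromo-2,4-bis(methoxymethoxy)benzene | COCOc1cc(OCOC)c(Br)cc1Br | intermediate
6 | 2-[5-bromo-2,4-bis(methoxymethoxy)phenyl]-1-[2-(4-methoxybenzyloxy)-4-(methoxymethoxy)phenyl]ethanone | COCOc1ccc(C(=O)Cc2cc(Br)c(OCOC)cc2OCOC)c(OCc2ccc(OC)cc2)c1 | intermediate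
7 | 2-[5-bromo-2,4-bis(methoxymethoxy)phenyl]-1-[2-hydroxy-4-(methoxymethoxy)phenyl]ethanone | COCOc1ccc(C(=O)Cc2cc(Br)c(OCOC)cc2OCOC)c(O)c1 | intermediate
8 | 2,4-dihydroxybenzaldehyde | O=Cc1ccc(O)cc1O | starting material
9 | prenyl bromide (1-bromo-3-methylbut-2-ene) | CC(C)=CCBr | starting material
10 | 2-hydroxy-4-(3-methylbut-2-enyloxy)benzaldehyde | O=Cc1ccc(OCC=C(C)C)cc1O | intermediate
11 | 2-(methoxymethoxy)-4-(3-methylbut-2-enyloxy)benzaldehyde | O=Cc1ccc(OCC=C(C)C)cc1OCOC | intermediate
12 | 6-(methoxymethoxy)-3-(2-methylbut-3-en-2-yl)-4-oxocyclohexa-1,5-diene-1-carbaldehyde (Claisen ortho-dienone, racemic, transient) | O=CC1=CC(C(C)(C)C=C)C(=O)C=C1OCOC | intermediate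
13 | 4-hydroxy-2-(methoxymethoxy)-5-(2-methylbut-3-en-2-yl)benzaldehyde | O=Cc1cc(C(C)(C)C=C)c(O)cc1OCOC | intermediate
14 | 2,4-bis(methoxymethoxy)-5-(2-methylbut-3-en-2-yl)benzaldehyde | O=Cc1cc(C(C)(C)C=C)c(OCOC)cc1OCOC | intermediate
15 | 2,4-bis(methoxymethoxy)-5-(2-methylbut-3-en-2-yl)benzoic acid | OC(=O)c1cc(C(C)(C)C=C)c(OCOC)cc1OCOC | intermediate
16 | 2-{2-[5-bromo-2,4-bis(methoxymethoxy)phenyl]acetyl}-5-(methoxymethoxy)phenyl 2,4-bis(methoxymethoxy)-5-(2-methylbut-3-en-2-yl)benzoate | COCOc1ccc(C(=O)Cc2cc(Br)c(OCOC)cc2OCOC)c(OC(=O)c2cc(C(C)(C)C=C)c(OCOC)cc2OCOC)c1 | intermediate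
17 | dichlorotitanium(IV) 2,3-diolate of the cis-2,3-dihydrobenzofuran-2,3-diol formed from 16 (titanadioxolane, racemic, idealised formula) | COCOc1ccc2c(c1)OC3(c4cc(C(C)(C)C=C)c(OCOC)cc4OCOC)O[Ti](Cl)(Cl)OC23Cc1cc(Br)c(OCOC)cc1OCOC | intermediate
18 | 3-[5-bromo-2,4-bis(methoxymethoxy)benzyl]-2-[2,4-bis(methoxymethoxy)-5-(2-methylbut-3-en-2-yl)phenyl]-6-(methoxymethoxy)benzofuran | COCOc1ccc2c(Cc3cc(Br)c(OCOC)cc3OCOC)c(-c3cc(C(C)(C)C=C)c(OCOC)cc3OCOC)oc2c1 | intermediate
19 | 2-[2,4-bis(methoxymethoxy)-5-(2-methylbut-3-en-2-yl)phenyl]-3-[2,4-bis(methoxymethoxy)-5-(4,4,5,5-tetramethyl-1,3,2-dioxaborolan-2-yl)benzyl]-6-(methoxymethoxy)benzofuran | COCOc1ccc2c(Cc3cc(B4OC(C)(C)C(C)(C)O4)c(OCOC)cc3OCOC)c(-c3cc(C(C)(C)C=C)c(OCOC)cc3OCOC)oc2c1 | intermediate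
20 | 2-hydroxy-4-(methoxymethoxy)-5-(2-methylbut-3-en-2-yl)benzaldehyde | O=Cc1cc(C(C)(C)C=C)c(OCOC)cc1O | intermediate
21 | ethyl (E)-2-bromo-3-[2-hydroxy-4-(methoxymethoxy)-5-(2-methylbut-3-en-2-yl)phenyl]prop-2-enoate (aryl cis to the ester) | Br/C(C(=O)OCC)=C/c1cc(C(C)(C)C=C)c(OCOC)cc1O | intermediate
22 | 3-bromo-7-(methoxymethoxy)-6-(2-methylbut-3-en-2-yl)-2H-chromen-2-one | C=CC(C)(C)c1cc2cc(Br)c(=O)oc2cc1OCOC | intermediate
23 | hexa-MOM ether of the target | C=CC(C)(C)c1cc(-c2oc3cc(OCOC)ccc3c2Cc2cc(-c3cc4cc(C(C)(C)C=C)c(OCOC)cc4oc3=O)c(OCOC)cc2OCOC)c(OCOC)cc1OCOC | intermediate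
24 | 3-{5-[(2-{2,4-dihydroxy-5-(2-methylbut-3-en-2-yl)phenyl}-6-hydroxybenzofuran-3-yl)methyl]-2,4-dihydroxyphenyl}-7-hydroxy-6-(2-methylbut-3-en-2-yl)-2H-chromen-2-one (CNP0380243.0, achiral) | C=CC(C)(C)c1cc(-c2oc3cc(O)ccc3c2Cc2cc(-c3cc4cc(C(C)(C)C=C)c(O)cc4oc3=O)c(O)cc2O)c(O)cc1O | target

Total step count: 17.
Longest linear sequence: 10 steps (8 → 10 → 11 → 13 → 14 → 15 → 16 → 18 → 19 → 23 → 24; steps 6–13, 16, 17).

Steps most likely to fail

1. Step 12 (key step). The titanium surface may deprotonate the acidic benzylic CH2 instead of reducing the ketone, and the enolate may then take the acyl group from the neighbouring ester onto carbon. Ketyls may also couple between molecules, and Lewis-acidic titanium or zinc chlorides may strip MOM groups. Fallback: the same furan is closed by the classical aryloxyacetic acid condensation, setting out from aldehyde 14 and phenol 7 and returning at 18. Aldehyde 14 is homologated with bromoform and KOH/LiCl in aqueous dioxane (Jocic-type) to the racemic mandelic acid 2-hydroxy-2-[2,4-bis(methoxymethoxy)-5-(2-methylbut-3-en-2-yl)phenyl]acetic acid F1. This is methylated on the carboxyl group (MeI, K2CO3, DMF) to the methyl mandelate F2. Mitsunobu etherification of F2 with phenol 7 (PPh3, DIAD, THF) gives the α-aryloxy ester F3, and LiOH in aqueous THF frees the α-aryloxy acid F4. Heating F4 in Ac2O with NaOAc at 120 °C should bring about intramolecular Perkin-type condensation onto the ketone with loss of CO2 and water, which gives 18.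

2. Step 8. The allyl group may migrate to C3 between the two oxygens instead of to C5. The freed phenol may add thermally across the new alkene, or the ether may simply fragment at 195 °C. Fallback: the quaternary carbon is installed by cross-coupling instead, setting out from 8 and returning at 14, so that 10, 11 and 13 are bypassed. Aldehyde 8 is brominated para to the 2-OH (Br2, AcOH) to 5-bromo-2,4-dihydroxybenzaldehyde F5, which is converted with NaH/MOMCl into 5-bromo-2,4-bis(methoxymethoxy)benzaldehyde F6. A palladium-catalysed, branch-selective (γ-selective) allyl–aryl Suzuki–Miyaura coupling of F6 with 3-methylbut-2-enylboronic acid pinacol ester (bulky biarylphosphine ligand, aq. K3PO4, THF, 40 °C) should give 14 directly.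

3. Step 15. The olefination may deliver mainly the geometric isomer with the aryl group trans to the ester, which lactonises only after isomerisation. At the temperature needed for that, vinylic substitution of bromide by the phenol (ring contraction) or decomposition may compete. Fallback: the coumarin is built onto ring C by condensation, with no bromocoumarin and no boronate, setting out from 18 and 20 and returning at 23, so that 19, 21 and 22 are bypassed. Bromide 18 is coupled with diethyl malonate (Pd(dba)2, P(t-Bu)3, K3PO4, toluene, 80 °C) to the aryl malonate F7. Saponification (NaOH, aq. EtOH), acidification to pH 3–4 and warming in toluene give, after decarboxylation, the arylacetic acid F8. Esterification of F8 with the phenol of salicylaldehyde 20 (EDC·HCl, DMAP, CH2Cl2), then DBU at 40 °C for the intramolecular Knoevenagel-type condensation (Perkin–Oglialoro logic), should give 23.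

Further compounds
F1 | step 12 | 2-hydroxy-2-[2,4-bis(methoxymethoxy)-5-(2-methylbut-3-en-2-yl)phenyl]acetic acid (racemic) | OC(C(O)=O)c1cc(C(C)(C)C=C)c(OCOC)cc1OCOC
F2 | step 12 | methyl 2-hydroxy-2-[2,4-bis(methoxymethoxy)-5-(2-methylbut-3-en-2-yl)phenyl]acetate (racemic) | COC(=O)C(O)c1cc(C(C)(C)C=C)c(OCOC)cc1OCOC
F3 | step 12 | methyl 2-(2-{2-[5-bromo-2,4-bis(methoxymethoxy)phenyl]acetyl}-5-(methoxymethoxy)phenoxy)-2-[2,4-bis(methoxymethoxy)-5-(2-methylbut-3-en-2-yl)phenyl]acetate (racemic) | COC(=O)C(Oc1cc(OCOC)ccc1C(=O)Cc1cc(Br)c(OCOC)cc1OCOC)c1cc(C(C)(C)C=C)c(OCOC)cc1OCOC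
F4 | step 12 | 2-(2-{2-[5-bromo-2,4-bis(methoxymethoxy)phenyl]acetyl}-5-(methoxymethoxy)phenoxy)-2-[2,4-bis(methoxymethoxy)-5-(2-methylbut-3-en-2-yl)phenyl]acetic acid (racemic) | OC(=O)C(Oc1cc(OCOC)ccc1C(=O)Cc1cc(Br)c(OCOC)cc1OCOC)c1cc(C(C)(C)C=C)c(OCOC)cc1OCOC
F5 | step 8 | 5-bromo-2,4-dihydroxybenzaldehyde | O=Cc1cc(Br)c(O)cc1O
F6 | step 8 | 5-bromo-2,4-bis(methoxymethoxy)benzaldehyde | O=Cc1cc(Br)c(OCOC)cc1OCOC
F7 | step 15 | diethyl 2-{5-[(2-{2,4-bis(methoxymethoxy)-5-(2-methylbut-3-en-2-yl)phenyl}-6-(methoxymethoxy)benzofuran-3-yl)methyl]-2,4-bis(methoxymethoxy)phenyl}malonate | COCOc1ccc2c(Cc3cc(C(C(=O)OCC)C(=O)OCC)c(OCOC)cc3OCOC)c(-c3cc(C(C)(C)C=C)c(OCOC)cc3OCOC)oc2c1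
F8 | step 15 | 2-{5-[(2-{2,4-bis(methoxymethoxy)-5-(2-methylbut-3-en-2-yl)phenyl}-6-(methoxymethoxy)benzofuran-3-yl)methyl]-2,4-bis(methoxymethoxy)phenyl}acetic acid | COCOc1ccc2c(Cc3cc(CC(O)=O)c(OCOC)cc3OCOC)c(-c3cc(C(C)(C)C=C)c(OCOC)cc3OCOC)oc2c1
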